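**Retrosynthetic overview**

1. Late stage: the C12 acid is freed from its allyl ester, the C8 ester comes from a Yamaguchi acylation, and C11=C13 from an Eschenmoser methylenation. The ring B triad (6α-OH, 7β side chain, 8α-O) is grown from the C6 ketone of a trans-decalin (Saegusa enone, then C8 borylation/oxidation, C7 alkylation, C6 reduction).
2. Key disconnection: ring A is cut at C1–C10 and C4–C5 and made in one operation by an aldol addition/aldol condensation annulation of 3-methylcyclohexane-1,2-dione (ring B) with glutaraldehyde (C1–C2–C3–C4–C15).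
3. Enabling feature: the C1 carbinol and the C15 formyl group are 1,5-related through C2–C4 (a glutaraldehyde unit); C1–OH lies β to C5, and C5 carries only H next to the oxygenated C6. Ring B can therefore enter as the C5/C6 α-diketone, whose enol carbon C10 is the nucleophile for C1 and whose C5 carbonyl is the electrophile for C4.
4. Ring order: ring B is bought and ring A is closed in step 1. The C4=C5 bond left by the condensation is then reduced, and C4/C5 are equilibrated next to CHO/C6=O to the trans-fused, all-equatorial decalin.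
5. Stereocentres: C1/C10 by catalyst control (step 1), C4/C5 thermodynamic (step 2), C8 and C7 by substrate control (steps 6 and 8), C6 by thermodynamic reduction (step 9).

Key step: step 1

Remark: all compounds carry the eudesmane numbering of the target (ring A = C1–C5, C10; ring B = C5–C10; C14 = angular methyl; C15 = formyl carbon; C11–C13 = acrylic acid unit), and the target is taken as the open 6-hydroxy 15-aldehyde that is drawn, not as a lactol tautomer.

**Route**

Step 1
Reactants: 1 3-methylcyclohexane-1,2-dione (enol form: 2-hydroxy-3-methylcyclohex-2-en-1-one); 2 glutaraldehyde (pentanedial)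
Product: 4 (4R,4aR)-4-hydroxy-4a-methyl-8-oxo-2,3,4,4a,5,6,7,8-octahydronaphthalene-1-carbaldehyde (1β-OH; 10β-CH3; C4=C5; 6-oxo; 15-CHO), via aldol adduct 3 (not isolated)
Conditions: 2 (3 equiv), quinidine- or quinine-derived bifunctional tertiary amine–squaramide (10 mol %; one pseudoenantiomer, chosen to deliver (4R,4aR)-4), pyrrolidine·AcOH (20 mol %), 4 Å MS, CH2Cl2, 0 → 25 °C
Reagents that add atoms: none
Why: Proposed new method: the tertiary amine of the catalyst deprotonates the acidic enol of 1 and the squaramide N–H bonds bind one formyl group of 2, so that the enol carbon C10 adds to C1 (aldol addition) and gives adduct 3 with the quaternary C10 and the C1 carbinol; the second formyl group is then converted by pyrrolidinium acetate into an enamine whose carbon C4 adds to the C5 carbonyl (now non-enolizable towards C10 and activated by the neighbouring C6 carbonyl), and E1cB loss of water gives the C4=C5 enal 4. The closest known reactions are the Robinson annulation (here with an aldol addition in place of the Michael addition), the amine-catalysed domino Michael/aldol reaction of cyclohexane-1,2-dione with enals (C3 of the dione as nucleophile, then enamine addition to a dione carbonyl) and Hajos–Parrish-type aldol condensations. Ring A is the only ring closed, by a 6-(enolexo)-exo-trig aldolization; attack on C6 instead of C5 would need a bridged seven-membered ring. C10 and C1 are set together in the intermolecular aldol addition by the catalyst (ion-paired enolate, hydrogen-bonded aldehyde), while C4 and C5 end up sp2 and are set in step 2. The step needs C-attack at C10 rather than at oxygen or at C7, which the enolate of the diosphenol secures under weak-base conditions, fast ring closure so that retro-aldol cleavage of 3 does not erode the selectivity, and control of the absolute and relative configuration at C10/C1, which is the unproven part.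

Step 2
Reactants: 4 enal-dione from step 1
Product: 6 (1R,4R,4aR,8aS)-4-hydroxy-4a-methyl-8-oxodecahydronaphthalene-1-carbaldehyde (trans-decalin; 1β-OH; 4α-CHO; 5α-H; 6-oxo), via epimer mixture 5 (not isolated)
Conditions: Zn, AcOH, THF, 0 °C → rt; then DBU (0.2 equiv), CH2Cl2, rt
Reagents that add atoms: none
Why: Zinc in acetic acid reduces the electron-poor C4=C5 bond of the 2-ene-1,4-dicarbonyl unit (dissolving-metal conjugate reduction), and because C5 is α to the C6 ketone and C4 is α to the formyl group, DBU equilibration should funnel the epimer mixture 5 to the trans-fused decalin with equatorial 4α-CHO (5α-H as in 5α-6-oxo steroids; an axial 4β-CHO would be 1,3-diaxial to the C10 methyl).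

Step 3
Reactants: 6 trans-decalin keto aldehyde
Product: 7 dimethyl acetal of 6 (4α-CH(OMe)2; 1β-OH; 6-oxo)
Conditions: MeOSiMe3 (3 equiv), Me3SiOTf (5 mol %), CH2Cl2, −78 °C; K2CO3, MeOH work-up
Reagents that add atoms: methoxytrimethylsilane, CO[Si](C)(C)C
Why: Silyl-triflate-catalysed acetalization under aprotic conditions at −78 °C is kinetically selective for the aldehyde over the hindered C6 ketone and should not epimerize C4, a transient C1 silyl ether being cleaved in the work-up.

Step 4
Reactants: 7 hydroxy keto acetal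
Product: 8 1β-O-tert-butyldimethylsilyl ether of 7 (6-ketone)
Conditions: tBuMe2SiOTf, 2,6-lutidine, CH2Cl2, −78 → 0 °C
Reagents that add atoms: tert-butyldimethylsilyl trifluoromethanesulfonate, CC(C)(C)[Si](C)(C)OS(=O)(=O)C(F)(F)F
Why: Silyl triflate silylation is needed for the hindered neopentyl-type C1 alcohol and, kept cold with a hindered base, should leave the ketone and the dimethyl acetal untouched.

Step 5
Reactants: 8 protected 6-ketone
Product: 10 C7=C8 enone (6-oxo-7-ene; 1β-OTBS; 4α-CH(OMe)2; 5α-H), via silyl enol ether 9 (not isolated)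
Conditions: LiN(iPr)2, Me3SiCl, THF, −78 °C; then Pd(OAc)2 (1.05 equiv), MeCN, rt
Reagents that add atoms: none
Why: Saegusa–Ito oxidation, in which kinetic deprotonation removes the accessible C7–H (C5–H is a hindered ring-fusion methine), the enolate is trapped as 9 and Pd(OAc)2 effects β-hydride elimination to the C7=C8 enone.

Step 6
Reactants: 10 enone
Product: 12 8α-hydroxy 6-ketone (1β-OTBS; 4α-CH(OMe)2), via 8α-boronate 11 (not isolated)
Conditions: B2pin2, CuCl (5 mol %), Xantphos (5 mol %), NaOtBu (10 mol %), MeOH (2 equiv), THF, rt; then NaBO3·4H2O, THF/H2O, rt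
Reagents that add atoms: sodium perborate (NaBO3), [Na+].[O-]OB=O
Why: Copper-catalysed conjugate borylation of a cyclic enone followed by C–B oxidation with retention, in which the boryl–copper should add syn across C7=C8 from the α face because the axial C10 methyl is 1,3-diaxial to the β face of C8, so that the new C8–O bond is α (equatorial).

Step 7
Reactants: 12 8α-hydroxy ketone
Product: 13 8α-O-triethylsilyl ether of 12
Conditions: Et3SiCl, imidazole, DMF, 0 °C
Reagents that add atoms: chlorotriethylsilane, CC[Si](Cl)(CC)CC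
Why: Standard silylation of the secondary alcohol, the triethylsilyl group being chosen because it can later be removed in the presence of the tert-butyldimethylsilyl ethers.

Step 8
Reactants: 13 8α-silyloxy ketone
Product: 14 7β-(allyloxycarbonylmethyl) 6-ketone (8α-OSiEt3)
Conditions: LiN(iPr)2, THF, −78 °C; allyl bromoacetate, DMPU, −78 → −40 °C
Reagents that add atoms: allyl bromoacetate, C=CCOC(=O)CBr
Why: Kinetic lithium enolate alkylation at C7 (the only α-methylene) with a reactive α-halo ester at low temperature, where β-silyloxy enolates do not eliminate; the electrophile should enter anti to the vicinal 8α-OSiEt3 group to give the equatorial 7β side chain, which is also the thermodynamic configuration of this epimerizable centre.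

Step 9
Reactants: 14 keto ester
Product: 15 6α-alcohol (7β-CH2CO2allyl; 8α-OSiEt3)
Conditions: SmI2 (2.5 equiv), H2O, THF, 0 °C
Reagents that add atoms: none
Why: Single-electron ketone reduction with SmI2/H2O, which like dissolving-metal reductions should give the thermodynamically preferred equatorial 6α-alcohol (hydride reagents would attack from the α face and give the axial 6β-alcohol) and which leaves the ester, silyl ethers and acetal untouched.

Step 10
Reactants: 15 6α-alcohol
Product: 16 6α-O-tert-butyldimethylsilyl ether of 15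
Conditions: tBuMe2SiOTf, 2,6-lutidine, CH2Cl2, −78 → 0 °C
Reagents that add atoms: tert-butyldimethylsilyl trifluoromethanesulfonate, CC(C)(C)[Si](C)(C)OS(=O)(=O)C(F)(F)F
Why: Silyl triflate silylation of the hindered 6α-alcohol, needed so that its alkoxide cannot lactonize onto the C12 ester in the next step.

Step 11
Reactants: 16 fully protected ester
Product: 19 allyl acrylate with C11=C13 in place (6α-OTBS; 8α-OSiEt3), via Mannich base 17 (not isolated), via ammonium iodide 18 (not isolated)
Conditions: LiN(iPr)2, THF, −78 °C; CH2=NMe2+ I−, −78 → 0 °C; then MeI, MeOH, rt; then DBU, CH2Cl2, rt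
Reagents that add atoms: N,N-dimethylmethyleneiminium iodide (Eschenmoser's salt), C=[N+](C)C.[I-]
Why: Eschenmoser methylenation, in which the ester enolate is aminomethylated (Mannich reaction), the amine is quaternized and E1cB loss of trimethylamine gives the 2-substituted acrylate without touching a stereocentre.

Step 12
Reactants: 19 acrylate
Product: 20 8α-alcohol (6α-OTBS; 1β-OTBS; 4α-CH(OMe)2)
Conditions: PPTS (0.2 equiv), MeOH, 0 °C → rt
Reagents that add atoms: none
Why: Acid-catalysed methanolysis cleaves the triethylsilyl ether selectively, the tert-butyldimethylsilyl ethers reacting much more slowly and the dimethyl acetal exchanging only with the solvent.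

Step 13
Reactants: 21 ethyl 2-(hydroxymethyl)acrylate
Product: 22 ethyl 2-[(tert-butyldimethylsilyloxy)methyl]acrylate
Conditions: tBuMe2SiCl, imidazole, DMF, rt
Reagents that add atoms: tert-butyldimethylsilyl chloride, CC(C)(C)[Si](C)(C)Cl
Why: Standard silylation of a primary allylic alcohol, so that the acid can later be activated without self-esterification.

Step 14
Reactants: 22 silyl-protected ethyl ester
Product: 23 2-[(tert-butyldimethylsilyloxy)methyl]acrylic acid
Conditions: LiOH·H2O, THF/H2O, 0 °C; then 1 M HCl to pH 3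
Reagents that add atoms: lithium hydroxide monohydrate (LiOH·H2O), [Li+].[OH-].O
Why: Saponification of the ethyl ester at 0 °C, which the silyl ether survives, followed by mild acidification to the free acid.

Step 15
Reactants: 20 8α-alcohol; 23 protected acrylic acid
Product: 25 8α-{2-[(tert-butyldimethylsilyloxy)methyl]acryloyl} ester of 20, via mixed anhydride 24 (not isolated)
Conditions: 23, 2,4,6-Cl3C6H2COCl, Et3N, THF, rt; then 20, DMAP, toluene, rt
Reagents that add atoms: none
Why: Yamaguchi esterification through the mixed anhydride 24, suited to a hindered secondary alcohol and to a base-sensitive acrylic acid; C8–OH is the only free hydroxyl and is acylated on oxygen with retention.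

Step 16
Reactants: 25 fully protected diester
Product: 26 allyl ester of the target (free 1β-OH, 6α-OH, CH2OH and 4α-CHO)
Conditions: 48% aq. HF, MeCN, 0 °C → rt
Reagents that add atoms: water, O
Why: Aqueous HF cleaves the three silyl ethers and hydrolyses the dimethyl acetal in one operation while the acrylate esters persist, the 4α-formyl group being equatorial and therefore configurationally stable, and short cold exposure being chosen to avoid 6,12-lactonization.

Step 17
Reactants: 26 allyl ester
Product: 27 target, (1R,4R,5S,6R,7S,8S,10R)-1,6-dihydroxy-8-{[2-(hydroxymethyl)prop-2-enoyl]oxy}-15-oxoeudesm-11(13)-en-12-oic acid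
Conditions: Pd(PPh3)4 (5 mol %), PhSiH3, CH2Cl2, 0 °C
Reagents that add atoms: none
Why: Deallylation catalysed by zerovalent palladium (Tsuji–Trost type, π-allyl transfer to the hydride donor) frees the C12 acid under neutral conditions that leave the acrylate ester and the aldehyde intact and give the hydroxy acid no acid catalyst for lactonization.

**Compound list**

1 | 3-methylcyclohexane-1,2-dione (enol form 2-hydroxy-3-methylcyclohex-2-en-1-one) | CC1=C(O)C(=O)CCC1 | starting material
2 | glutaraldehyde (pentanedial) | O=CCCCC=O | starting material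
3 | (3S)-3-[(1R)-1-hydroxy-5-oxopentyl]-3-methylcyclohexane-1,2-dione (aldol adduct) | O=CCCC[C@@H](O)[C@]1(C)CCCC(=O)C1=O | intermediate
4 | (4R,4aR)-4-hydroxy-4a-methyl-8-oxo-2,3,4,4a,5,6,7,8-octahydronaphthalene-1-carbaldehyde (1β-OH, 10β-CH3, C4=C5, 6-oxo, 15-CHO) | C1C[C@]2(C)C(C(=O)C1)=C(C=O)CC[C@H]2O | intermediate
5 | 4-hydroxy-4a-methyl-8-oxodecahydronaphthalene-1-carbaldehyde, mixture of epimers at C4 and C5 (C1 and C10 as in 4) | C1C[C@]2(C)C(C(=O)C1)C(C=O)CC[C@H]2O | intermediate
6 | (1R,4R,4aR,8aS)-4-hydroxy-4a-methyl-8-oxodecahydronaphthalene-1-carbaldehyde (trans-decalin, 1β-OH, 4α-CHO, 5α-H, 6-oxo, 10β-CH3) | C1C[C@]2(C)[C@@H](C(=O)C1)[C@H](C=O)CC[C@H]2O | intermediate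
7 | dimethyl acetal of 6 (4α-CH(OMe)2, 1β-OH, 6-oxo) | C1C[C@]2(C)[C@@H](C(=O)C1)[C@H](C(OC)OC)CC[C@H]2O | intermediate
8 | 1β-O-TBS ether of 7 (6-ketone) | C1C[C@]2(C)[C@@H](C(=O)C1)[C@H](C(OC)OC)CC[C@H]2O[Si](C)(C)C(C)(C)C | intermediate
9 | trimethylsilyl enol ether of 8 (C6(OSiMe3)=C7) | C1C[C@]2(C)[C@@H](C(O[Si](C)(C)C)=C1)[C@H](C(OC)OC)CC[C@H]2O[Si](C)(C)C(C)(C)C | intermediate
10 | C7=C8 enone (6-oxo-7-ene, 1β-OTBS, 4α-CH(OMe)2, 5α-H, 10β-CH3) | O=C1C=CC[C@]2(C)[C@@H]1[C@H](C(OC)OC)CC[C@H]2O[Si](C)(C)C(C)(C)C | intermediate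
11 | 8α-(pinacolboryl) 6-ketone | CC1(C)OB(OC1(C)C)[C@H]3C[C@]2(C)[C@@H](C(=O)C3)[C@H](C(OC)OC)CC[C@H]2O[Si](C)(C)C(C)(C)C | intermediate
12 | 8α-hydroxy 6-ketone (1β-OTBS, 4α-CH(OMe)2) | O[C@H]1C[C@]2(C)[C@@H](C(=O)C1)[C@H](C(OC)OC)CC[C@H]2O[Si](C)(C)C(C)(C)C | intermediate
13 | 8α-O-triethylsilyl ether of 12 | CC[Si](CC)(CC)O[C@H]1C[C@]2(C)[C@@H](C(=O)C1)[C@H](C(OC)OC)CC[C@H]2O[Si](C)(C)C(C)(C)C | intermediate
14 | 7β-(allyloxycarbonylmethyl) 6-ketone (8α-OSiEt3) | CC[Si](CC)(CC)O[C@H]1C[C@]2(C)[C@@H](C(=O)[C@@H]1CC(=O)OCC=C)[C@H](C(OC)OC)CC[C@H]2O[Si](C)(C)C(C)(C)C | intermediate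
15 | 6α-alcohol (7β-CH2CO2allyl, 8α-OSiEt3) | CC[Si](CC)(CC)O[C@H]1C[C@]2(C)[C@@H]([C@@H](O)[C@@H]1CC(=O)OCC=C)[C@H](C(OC)OC)CC[C@H]2O[Si](C)(C)C(C)(C)C | intermediate
16 | 6α-O-TBS ether of 15 | CC[Si](CC)(CC)O[C@H]1C[C@]2(C)[C@@H]([C@@H](O[Si](C)(C)C(C)(C)C)[C@@H]1CC(=O)OCC=C)[C@H](C(OC)OC)CC[C@H]2O[Si](C)(C)C(C)(C)C | intermediate
17 | Mannich base: C11 carries CH2NMe2 (C11 epimers) | CC[Si](CC)(CC)O[C@H]1C[C@]2(C)[C@@H]([C@@H](O[Si](C)(C)C(C)(C)C)[C@@H]1C(CN(C)C)C(=O)OCC=C)[C@H](C(OC)OC)CC[C@H]2O[Si](C)(C)C(C)(C)C | intermediate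
18 | trimethylammonium iodide of 17 | CC[Si](CC)(CC)O[C@H]1C[C@]2(C)[C@@H]([C@@H](O[Si](C)(C)C(C)(C)C)[C@@H]1C(C[N+](C)(C)C)C(=O)OCC=C)[C@H](C(OC)OC)CC[C@H]2O[Si](C)(C)C(C)(C)C.[I-] | intermediate
19 | allyl acrylate with C11=C13 (6α-OTBS, 8α-OSiEt3, 1β-OTBS, 4α-CH(OMe)2) | CC[Si](CC)(CC)O[C@H]1C[C@]2(C)[C@@H]([C@@H](O[Si](C)(C)C(C)(C)C)[C@@H]1C(=C)C(=O)OCC=C)[C@H](C(OC)OC)CC[C@H]2O[Si](C)(C)C(C)(C)C | intermediate
20 | 8α-alcohol of 19 | O[C@H]1C[C@]2(C)[C@@H]([C@@H](O[Si](C)(C)C(C)(C)C)[C@@H]1C(=C)C(=O)OCC=C)[C@H](C(OC)OC)CC[C@H]2O[Si](C)(C)C(C)(C)C | intermediate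
21 | ethyl 2-(hydroxymethyl)acrylate | C=C(CO)C(=O)OCC | starting material
22 | ethyl 2-[(tert-butyldimethylsilyloxy)methyl]acrylate | C=C(CO[Si](C)(C)C(C)(C)C)C(=O)OCC | intermediate
23 | 2-[(tert-butyldimethylsilyloxy)methyl]acrylic acid | C=C(CO[Si](C)(C)C(C)(C)C)C(=O)O | intermediate
24 | mixed anhydride of 23 with 2,4,6-trichlorobenzoic acid | C=C(CO[Si](C)(C)C(C)(C)C)C(=O)OC(=O)c1c(Cl)cc(Cl)cc1Cl | intermediate
25 | 8α-{2-[(tert-butyldimethylsilyloxy)methyl]acryloyl} ester of 20 | C=C(CO[Si](C)(C)C(C)(C)C)C(=O)O[C@H]1C[C@]2(C)[C@@H]([C@@H](O[Si](C)(C)C(C)(C)C)[C@@H]1C(=C)C(=O)OCC=C)[C@H](C(OC)OC)CC[C@H]2O[Si](C)(C)C(C)(C)C | intermediate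
26 | allyl ester of the target | C=C(CO)C(=O)O[C@H]1C[C@]2(C)[C@@H]([C@@H](O)[C@@H]1C(=C)C(=O)OCC=C)[C@H](C=O)CC[C@H]2O | intermediate
27 | (1R,4R,5S,6R,7S,8S,10R)-1,6-dihydroxy-8-{[2-(hydroxymethyl)prop-2-enoyl]oxy}-15-oxoeudesm-11(13)-en-12-oic acid | C=C(CO)C(=O)O[C@H]1C[C@]2(C)[C@@H]([C@@H](O)[C@@H]1C(=C)C(=O)O)[C@H](C=O)CC[C@H]2O | target

**Step count**

Total steps: 17. Longest linear sequence: 15 steps (steps 1–12 and 15–17, from 1 to 27); steps 13 and 14 prepare the acyl fragment 23.

**Steps most likely to fail**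

1. Step 1 (Proposed new method). What may go wrong: retro-aldol cleavage of the crowded adduct 3 before ring closure, amine-induced oligomerization of 2, condensation at C7 instead of addition at C10, and weak control of the C10/C1 configuration. Fallback with known chemistry, in which the two ring A bonds are made one after the other: from 1, palladium-catalysed asymmetric allylic alkylation with prop-2-ene-1,1-diyl diacetate (Pd2(dba)3·CHCl3, N,N′-bis(2-diphenylphosphinobenzoyl)cyclohexane-1,2-diamine, Cs2CO3, CH2Cl2) forms the C1–C10 bond irreversibly and should give (3S)-3-[(1R)-1-acetoxyprop-2-enyl]-3-methylcyclohexane-1,2-dione F1. Cross-metathesis with 4,4-diethoxybut-1-ene (second-generation Grubbs catalyst, (H2IMes)(PCy3)Cl2Ru=CHPh, CH2Cl2, 40 °C) extends the chain to the E-alkenyl acetal F2, and hydrogenation (H2, Pd/C, EtOAc) gives the saturated acetoxy acetal F3. Treatment with 1 M HCl in THF and then piperidinium acetate in toluene at 80 °C unmasks the aldehyde and closes ring A by the intramolecular aldol condensation of C4 onto C5, giving the O-acetate of the enal F4. K2CO3 in MeOH removes the acetate and the route is rejoined at 4.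

2. Step 6. What may go wrong: slow borylcupration at the hindered C8, or addition from the β face, which would place the C8 oxygen axial. Fallback that changes the mechanism of oxygen delivery: from 10, Weitz–Scheffer epoxidation (tBuOOH, DBU, CH2Cl2) should give the 7α,8α-epoxy 6-ketone F5 by attack of the peroxide anion anti to the angular methyl; reductive opening of the Cα–O bond with PhSeNa (from (PhSe)2 and NaBH4, EtOH, AcOH) then gives the 8α-hydroxy ketone, and the route is rejoined at 12.

3. Step 9. What may go wrong: hydrogen delivery under kinetic control from the open α face (axial 6β-alcohol), or attack of the samarium alkoxide on the C12 allyl ester (6,12-lactonization). Fallback that moves the reduction to a classical thermodynamic dissolving-metal step: from 14, deallylation (Pd(PPh3)4, PhSiH3, CH2Cl2) gives the keto acid F6; Li in liquid NH3/THF/tBuOH at −78 °C reduces the ketone to the equatorial alcohol while the carboxylate is inert, giving the 6α-hydroxy acid F7; allyl bromide and KHCO3 in DMF re-form the allyl ester, and the route is rejoined at 15.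

Further compounds
F1 | step 1 | (3S)-3-[(1R)-1-acetoxyprop-2-enyl]-3-methylcyclohexane-1,2-dione | C=C[C@@H](OC(C)=O)[C@]1(C)CCCC(=O)C1=O
F2 | step 1 | (3S)-3-[(1R,2E)-1-acetoxy-5,5-diethoxypent-2-enyl]-3-methylcyclohexane-1,2-dione | CCOC(OCC)C/C=C/[C@@H](OC(C)=O)[C@]1(C)CCCC(=O)C1=O
F3 | step 1 | (3S)-3-[(1R)-1-acetoxy-5,5-diethoxypentyl]-3-methylcyclohexane-1,2-dione | CCOC(OCC)CCC[C@@H](OC(C)=O)[C@]1(C)CCCC(=O)C1=O
F4 | step 1 | O-acetate of 4, (4R,4aR)-4-acetoxy-4a-methyl-8-oxo-2,3,4,4a,5,6,7,8-octahydronaphthalene-1-carbaldehyde | C1C[C@]2(C)C(C(=O)C1)=C(C=O)CC[C@H]2OC(C)=O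
F5 | step 6 | 7α,8α-epoxy 6-ketone (1β-OTBS, 4α-CH(OMe)2) | O1[C@H]2C[C@]3(C)[C@@H](C(=O)[C@@H]12)[C@H](C(OC)OC)CC[C@H]3O[Si](C)(C)C(C)(C)C
F6 | step 9 | keto acid from 14 (7β-CH2CO2H, 8α-OSiEt3, 6-oxo) | CC[Si](CC)(CC)O[C@H]1C[C@]2(C)[C@@H](C(=O)[C@@H]1CC(=O)O)[C@H](C(OC)OC)CC[C@H]2O[Si](C)(C)C(C)(C)C
F7 | step 9 | 6α-hydroxy acid (7β-CH2CO2H, 8α-OSiEt3) | CC[Si](CC)(CC)O[C@H]1C[C@]2(C)[C@@H]([C@@H](O)[C@@H]1CC(=O)O)[C@H](C(OC)OC)CC[C@H]2O[Si](C)(C)C(C)(C)C
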